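## Retrosynthetic overview
1. Target 11 ⇒ triol 9. Both angelates go on last, because the tertiary 4-OH does not acylate.
2. Second ring, five-membered (C5–C4 = farnesane C6–C10): a C5 radical from the 5α,6α-epoxide 8 closes onto the C4 isopropyl ketone. The ketone oxygen stands in for the biosynthetic 1,2-H shift and water capture at C4.
3. 8 ⇒ 7 ⇒ aldehyde 5 + 3-methylbutan-2-one. The aldol sets C2, and the new OH then directs the epoxidation.
4. First ring, seven-membered (C10–C1 = farnesane C1–C7): the linalyl-type allyl cation equivalent (π-allyl-Pd) of 2 is captured by C7, acting as a dienamine α-carbon. This is the nerolidyl → cycloheptenyl closure, made enantioselective.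
5. 2 ⇒ linalyl acetate 1. The rings form in the order seven then five, as in the biosynthesis.

Assumption: daucane numbering is used throughout (C1 quaternary fusion carbon, C2/C6 ester carbinols, C4 isopropyl carbinol, C5 fusion CH, C8=C9 ring alkene, α = face of H-5), and the route is written for the enantiomer of TRIP that delivers (R)-5 in step 2.

## Route

Step 1
Reactants: 1 (±)-linalyl acetate
Product: 2 (±)-(6E)-3,7-dimethyl-8-oxoocta-1,6-dien-3-yl acetate (8-oxolinalyl acetate)
Conditions: SeO2 (1.1 equiv), 1,4-dioxane, 80 °C
Reagents that add atoms: selenium dioxide O=[Se]=O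
Why: Riley allylic oxidation (ene reaction, then [2,3]-shift) attacks only the E-methyl group of the electron-rich trisubstituted alkene and runs on to the (E)-enal, leaving the vinyl group and tertiary acetate untouched, and no stereocentre needs control because C3 of 1 becomes planar in step 2.

Step 2
Reactants: 2 8-oxolinalyl acetate
Product: 5 (1R)-1,5-dimethylcyclohepta-2,5-diene-1-carbaldehyde, via N-benzhydryl dienamine 3 (not isolated), via N-benzhydryl aldimine 4 (not isolated)
Conditions: Ph2CHNH2 (40 mol%), TRIP (10 mol%, the antipode that gives (R)-5), Pd(PPh3)4 (5 mol%), 5 Å MS, toluene (0.01 M), 40 °C; then 1 M HCl/Et2O, rt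
Reagents that add atoms: water O
Why: Proposed new method: an intramolecular, deconjugative Tsuji–Trost α-allylation whose closest known reaction type is the Pd/chiral phosphoric acid/primary amine α-allylation of α-branched aldehydes; the amine turns the α-methyl enal into a dienamine whose C5=C6 geometry equilibrates, Pd(0)/acid ionises the tertiary acetate to a π-allyl that also equilibrates (π-σ-π), and only α-carbon to unsubstituted allyl terminus closes productively (α to the tertiary terminus would join two quaternary carbons, γ to the primary terminus would put the whole allyl unit inside a five-membered ring, and γ to the tertiary terminus gives a cis-divinylcyclopropane that Cope-rearranges to the same ring), the non-enolisable imine 4 makes closure irreversible, and the quaternary C1 is set by the phosphate that bridges the enamine N–H and the cationic allyl-Pd.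

Step 3
Reactants: 5 (1R)-1,5-dimethylcyclohepta-2,5-diene-1-carbaldehyde; 6 3-methylbutan-2-one
Product: 7 (1S)-1-[(1R)-1,5-dimethylcyclohepta-2,5-dien-1-yl]-1-hydroxy-4-methylpentan-3-one
Conditions: D-proline (30 mol%), 6/DMSO 1:4, rt
Reagents that add atoms: 3-methylbutan-2-one CC(C)C(C)=O
Why: Proline-catalysed direct aldol (Houk–List transition state) in which the enamine forms only on the methyl side of 6 and the non-enolisable, pivaldehyde-like aldehyde is the ideal acceptor; D-proline delivers the enamine to the aldehyde Si face and so sets C2 as (S) under catalyst control.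

Step 4
Reactants: 7 aldol adduct
Product: 8 (1S)-1-[(1S,6S,7R)-3,6-dimethyl-8-oxabicyclo[5.1.0]oct-3-en-6-yl]-1-hydroxy-4-methylpentan-3-one (5α,6α-epoxide, cis to the side chain)
Conditions: VO(acac)2 (5 mol%), t-BuOOH (1.1 equiv, decane), toluene, 0 °C to rt
Reagents that add atoms: tert-butyl hydroperoxide CC(C)(C)OO
Why: Hydroxyl-directed vanadium epoxidation (Sharpless–Michaelson type) in which the vanadate ester of the C2-OH reaches the homoallylic C5=C6 bond more easily than the bishomoallylic C8=C9 bond and can deliver oxygen only to the ring face that carries the carbinol chain, which sets C5 and C6 (α-epoxide).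

Step 5
Reactants: 8 epoxy ketone
Product: 9 (1S,3R,3aS,4S,8aR)-6,8a-dimethyl-3-(propan-2-yl)-1,2,3,3a,4,5,8,8a-octahydroazulene-1,3,4-triol (dauc-8-ene-2α,4β,6α-triol, trans-fused)
Conditions: Cp2TiCl2 (2.5 equiv), Mn dust (8 equiv), degassed THF, rt, Ti(III) solution added slowly to 8 (0.01 M); then 1 M HCl
Reagents that add atoms: none
Why: Titanocene(III) epoxide opening (Nugent–RajanBabu) followed by 5-exo radical addition to a carbonyl, in which Ti(III) breaks the more hindered C5–O bond so the bulky OTi stays on C6 with its configuration, the C5 radical adds to the Ti-activated C4 ketone anti to that α-OTi group (H-5 α, trans fusion) with the isopropyl turned to the open α side away from the C1 methyl (4β-OH), and a second Ti(III) reduces the alkoxyl radical and makes the addition irreversible.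

Step 6
Reactants: 9 triol; 10 angelic acid
Product: 11 2α,6α-diangeloyloxy-4β-hydroxydauc-8-ene (target CNP0303897.1)
Conditions: 10 (6 equiv), 2,4,6-trichlorobenzoyl chloride (6 equiv), Et3N (6 equiv), toluene, rt, 2 h; then 9, 80 °C, no DMAP
Reagents that add atoms: angelic acid C/C=C(/C)C(=O)O
Why: Yamaguchi-type mixed-anhydride esterification run without a nucleophilic catalyst, which acylates the two secondary alcohols without Z-to-E isomerisation of the angelate while the tertiary 4-OH stays free, and no stereocentre is touched.

## Compound list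
1 | (±)-linalyl acetate | CC(C)=CCCC(C)(C=C)OC(C)=O | starting material
2 | (±)-(E)-8-oxolinalyl acetate | CC(=O)OC(C)(C=C)CC/C=C(\C)C=O | intermediate
3 | N-benzhydryl dienamine of 2 (ring-closing Z geometry at the new C=C) | CC(=O)OC(C)(C=C)C/C=C\C(C)=C\NC(c1ccccc1)c1ccccc1 | intermediate
4 | N-benzhydryl aldimine of 5 | C(=NC(c1ccccc1)c1ccccc1)[C@@]1(C)C=CCC(C)=CC1 | intermediate
5 | (1R)-1,5-dimethylcyclohepta-2,5-diene-1-carbaldehyde | O=C[C@@]1(C)C=CCC(C)=CC1 | intermediate
6 | 3-methylbutan-2-one | CC(C)C(C)=O | starting material
7 | (1S)-1-[(1R)-1,5-dimethylcyclohepta-2,5-dien-1-yl]-1-hydroxy-4-methylpentan-3-one | CC(C)C(=O)C[C@H](O)[C@]1(C)CC=C(C)CC=C1 | intermediate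
8 | 5α,6α-epoxide of 7 | CC(C)C(=O)C[C@H](O)[C@]1(C)CC=C(C)C[C@@H]2O[C@H]12 | intermediate
9 | (1R,2S,4R,5S,6S)-dauc-8-ene-2,4,6-triol | O[C@H]1CC(C)=CC[C@@]2(C)[C@@H](O)C[C@@](O)(C(C)C)[C@H]12 | intermediate
10 | angelic acid, (Z)-2-methylbut-2-enoic acid | C/C=C(/C)C(=O)O | starting material
11 | 2α,6α-diangeloyloxy-4β-hydroxydauc-8-ene | C/C=C(/C)C(=O)O[C@H]1CC(C)=CC[C@@]2(C)[C@@H](OC(=O)/C(C)=C\C)C[C@@](O)(C(C)C)[C@H]12 | target

## Step count and risks
Total steps: 6. Longest linear sequence: 6 (1 → 2 → 5 → 7 → 8 → 9 → 11). No protecting groups are used.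

**Risk 1, step 2.** The ring closure, its regiochemistry and its ee are all unprecedented in this combination.
- The fallback sets out from 1 and returns at 5. It replaces the polar closure by a radical one and takes the absolute configuration from an asymmetric epoxidation.
- Catalytic SeO2/t-BuOOH, followed by NaBH4, stops at (E)-8-hydroxylinalyl acetate F1.
- Sharpless epoxidation (Ti(OiPr)4, L-(+)-DIPT, t-BuOOH) gives the (6S,7S)-epoxy alcohol F2.
- Cp2TiCl opens F2 to the tertiary C7 radical. This closes 7-endo on the vinyl group and expels acetate, the known titanocene closure of linalyl systems.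
- The product is (1S,2S)-2-(hydroxymethyl)-2,5-dimethylcyclohept-4-en-1-ol F3. Its quaternary-carbon epimer is removed by chromatography, which is possible because the carbinol carbon is a single configuration.
- TEMPO/PhI(OAc)2 oxidises only the primary alcohol, giving the β-hydroxy aldehyde F4.
- Burgess dehydration can eliminate only toward C6 and gives 5.

**Risk 2, step 4.** The more electron-rich C8=C9 bond may be epoxidised in competition.
- The fallback sets out from 7 and returns at 8. It replaces oxygen transfer by reversible iodonium formation with proximity-controlled capture.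
- Boc2O/DMAP gives the tert-butyl carbonate F5.
- IBr in toluene at −80 °C forms iodonium ions reversibly on both alkenes. Only the one on C5=C6 can be trapped, 6-exo, by the carbonate.
- This gives the cyclic iodocarbonate F6, with O on C5 on the chain face and I on C6 anti to it.
- K2CO3/MeOH cleaves the carbonate, and the C5 alkoxide displaces the iodide to give the same α-epoxide 8.

**Risk 3, step 5.** Radical addition to a hindered ketone is reversible, Ti(III) deoxygenation competes, and the trans closure is strained.
- The fallback sets out from 5 and returns at 9. It uses an irreversible radical acceptor and brings in the isopropyl group afterwards.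
- LiCH2CN (THF, −78 °C) followed by separation of the C2 epimers gives the β-hydroxynitrile F7.
- Directed epoxidation as in step 4 gives the epoxynitrile F8.
- Cp2TiCl closes the C5 radical 5-exo onto the nitrile. Acid hydrolysis of the titanium imide gives 2α,6α-dihydroxy-11,12,13-trinordauc-8-en-4-one F9.
- i-PrMgCl/CeCl3 (THF, −78 °C) adds to F9 from the α face, anti to the C1 methyl, and gives 9.

## Further compounds
F1 | step 2 | (E)-8-hydroxylinalyl acetate | CC(=O)OC(C)(C=C)CC/C=C(\C)CO
F2 | step 2 | (6S,7S)-6,7-epoxy-8-hydroxylinalyl acetate | CC(=O)OC(C)(C=C)CC[C@@H]1O[C@@]1(C)CO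
F3 | step 2 | (1S,2S)-2-(hydroxymethyl)-2,5-dimethylcyclohept-4-en-1-ol | OC[C@]1(C)CC=C(C)CC[C@@H]1O
F4 | step 2 | (1R,7S)-7-hydroxy-1,4-dimethylcyclohept-3-ene-1-carbaldehyde | O=C[C@]1(C)CC=C(C)CC[C@@H]1O
F5 | step 4 | tert-butyl carbonate of 7 | CC(C)C(=O)C[C@H](OC(=O)OC(C)(C)C)[C@]1(C)CC=C(C)CC=C1
F6 | step 4 | cyclic C2,C5-carbonate with 6β-iodide | CC(C)C(=O)C[C@@H]1OC(=O)O[C@H]2[C@H](I)CC(C)=CC[C@@]12C
F7 | step 5 | (3S)-3-[(1R)-1,5-dimethylcyclohepta-2,5-dien-1-yl]-3-hydroxypropanenitrile | N#CC[C@H](O)[C@]1(C)CC=C(C)CC=C1
F8 | step 5 | 5α,6α-epoxide of F7 | N#CC[C@H](O)[C@]1(C)CC=C(C)C[C@@H]2O[C@H]12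
F9 | step 5 | 2α,6α-dihydroxy-11,12,13-trinordauc-8-en-4-one | O[C@H]1CC(C)=CC[C@@]2(C)[C@@H](O)CC(=O)[C@H]12
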